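**Retrosynthetic overview**

1. Last disconnection: the bond between the quaternary ring carbon and the geranyl CH2. The target comes from a flat, achiral, fully aromatic methylene-bis(acylphloroglucinol) and geranyl acetate by a catalytic enantioselective dearomative C-geranylation, which creates the dienone and the only stereocentre in one step.
2. The aromatic dimer is cut at the methylene bridge into a butyryl-prenyl-phloroglucinol (ring A), an acetyl-methyl-phloroglucinol (ring B) and formaldehyde (Mannich base, then ortho-quinone methide, then C–C union).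
3. The ring A monomer comes from phloroglucinol (Friedel–Crafts butyrylation, C-prenylation); the ring B monomer comes from 2,4,6-trihydroxytoluene (Friedel–Crafts acetylation).
4. Ring order: no ring is built. Both six-membered rings are bought as arenes; ring A stays aromatic and ring B is dearomatised in the final step. No protecting groups are used.

Assumption: the target is one drawn tautomer of a rapidly equilibrating enol system, and in that drawing the quaternary centre is (R). The sense of induction of the Trost ligand on this substrate cannot be predicted with certainty; the ligand is used as whichever enantiomer delivers the drawn configuration in a pilot run.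

**Route**

Step 1
Reactants: 1 phloroglucinol (benzene-1,3,5-triol)
Product: 2 1-(2,4,6-trihydroxyphenyl)butan-1-one
Conditions: butyryl chloride (1.05 equiv), AlCl3 (3.5 equiv), PhNO2/CH2Cl2, 0 °C to 40 °C; then ice/aq. HCl
Reagents that add atoms: butyryl chloride (butanoyl chloride), CCCC(=O)Cl
Why: Friedel–Crafts C-acylation of the symmetric, very electron-rich triol stops after one acyl group because the chelated aryl ketone–AlCl3 complex is deactivated; all three ring positions are equivalent, so one product forms.

Step 2
Reactants: 2 1-(2,4,6-trihydroxyphenyl)butan-1-one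
Product: 3 1-[2,4,6-trihydroxy-3-(3-methylbut-2-en-1-yl)phenyl]butan-1-one
Conditions: prenyl bromide (1.0 equiv), 10% aq. KOH, 0 °C, 2 h; then aq. HCl
Reagents that add atoms: prenyl bromide (1-bromo-3-methylbut-2-ene), CC(C)=CCBr
Why: C-alkylation (SN2) of the ambident phloroglucinolate in water, where solvated phenolate oxygens favour attack through carbon; the two free ring carbons are equivalent, and one equivalent of bromide limits double prenylation.

Step 3
Reactants: 4 2,4,6-trihydroxytoluene (2-methylbenzene-1,3,5-triol)
Product: 5 1-(2,4,6-trihydroxy-3-methylphenyl)ethan-1-one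
Conditions: acetyl chloride (1.0 equiv), AlCl3 (3.5 equiv), PhNO2/CH2Cl2, 0 °C to rt; then ice/aq. HCl
Reagents that add atoms: acetyl chloride, CC(=O)Cl
Why: Friedel–Crafts C-acylation at one of the two equivalent free ring carbons; the first acyl group deactivates the ring towards a second.

Step 4
Reactants: 5 1-(2,4,6-trihydroxy-3-methylphenyl)ethan-1-one; 3 1-[2,4,6-trihydroxy-3-(3-methylbut-2-en-1-yl)phenyl]butan-1-one
Product: 8 1-[3-[(3-acetyl-2,4,6-trihydroxy-5-methylphenyl)methyl]-2,4,6-trihydroxy-5-(3-methylbut-2-en-1-yl)phenyl]butan-1-one, via Mannich base 6 (not isolated), via ortho-quinone methide 7 (not isolated)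
Conditions: 5, 37% aq. CH2O (1.05 equiv), 40% aq. Me2NH (1.1 equiv), EtOH, 0 °C to rt; evaporate; then 3 (1.0 equiv), dioxane, 90 °C, N2 sweep
Reagents that add atoms: formaldehyde, C=O; dimethylamine, CNC (its atoms stay only in 6 and leave again as the free amine)
Why: Mannich aminomethylation at the only free ring carbon of 5, then thermal loss of dimethylamine, gives an ortho-quinone methide that is trapped by Michael (Friedel–Crafts-type) addition of the only free ring carbon of 3, so the cross-dimer forms without the statistical homodimers of a direct formaldehyde condensation; no stereocentre is formed.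

Step 5
Reactants: 8 1-[3-[(3-acetyl-2,4,6-trihydroxy-5-methylphenyl)methyl]-2,4,6-trihydroxy-5-(3-methylbut-2-en-1-yl)phenyl]butan-1-one; 9 geranyl acetate [(2E)-3,7-dimethylocta-2,6-dien-1-yl acetate]
Product: 10 (4R)-2-acetyl-6-{[3-butanoyl-2,4,6-trihydroxy-5-(3-methylbut-2-en-1-yl)phenyl]methyl}-4-[(2E)-3,7-dimethylocta-2,6-dien-1-yl]-3,5-dihydroxy-4-methylcyclohexa-2,5-dien-1-one (CNP0227753.1)
Conditions: Pd2(dba)3·CHCl3 (2.5 mol %; dba = dibenzylideneacetone), DACH-phenyl Trost ligand (7.5 mol %, the enantiomer that gives (R)-10), Et3N (2 equiv), 9 (1.0 equiv, slow addition), degassed THF, 0 °C to rt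
Reagents that add atoms: none
Why: Proposed new method: zerovalent palladium ionises geranyl acetate to a cationic η3-geranyl complex of divalent palladium held in the chiral pocket of the Trost ligand, and the triethylammonium phloroglucinolate of 8 attacks its unsubstituted CH2 terminus from outside through the methyl-bearing carbon of ring B, the only ring carbon that is neither acylated nor crowded (the prenyl-bearing carbon of ring A and the two bridge carbons are more hindered, and any O-geranyl ether is re-ionised by the catalyst and funnels to the C-alkylated vinylogous acid); the ligand distinguishes the two faces of ring B, whose flanks differ strongly (chelated acetyl side against arylmethyl side), so the (R) quaternary centre is set in the C–C bond-forming event, while the E alkene is kept because attack is at the CH2 end and the tertiary σ-allyl needed for E/Z exchange is disfavoured; the closest known reaction type is the Tsuji–Trost asymmetric allylic alkylation in its intermolecular dearomatising form (naphthols, fully substituted acylphloroglucinols).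

**Compound list**

1 | phloroglucinol (benzene-1,3,5-triol) | Oc1cc(O)cc(O)c1 | starting material
2 | 1-(2,4,6-trihydroxyphenyl)butan-1-one | CCCC(=O)c1c(O)cc(O)cc1O | intermediate
3 | 1-[2,4,6-trihydroxy-3-(3-methylbut-2-en-1-yl)phenyl]butan-1-one (ring A monomer) | CCCC(=O)c1c(O)cc(O)c(CC=C(C)C)c1O | intermediate
4 | 2,4,6-trihydroxytoluene (2-methylbenzene-1,3,5-triol) | Cc1c(O)cc(O)cc1O | starting material
5 | 1-(2,4,6-trihydroxy-3-methylphenyl)ethan-1-one (ring B monomer) | CC(=O)c1c(O)c(C)c(O)cc1O | intermediate
6 | 1-[3-[(dimethylamino)methyl]-2,4,6-trihydroxy-5-methylphenyl]ethan-1-one (Mannich base, not isolated) | CC(=O)c1c(O)c(C)c(O)c(CN(C)C)c1O | intermediate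
7 | 2-acetyl-3,5-dihydroxy-4-methyl-6-methylidenecyclohexa-2,4-dien-1-one (ortho-quinone methide, not isolated) | CC(=O)C1=C(O)C(C)=C(O)C(=C)C1=O | intermediate
8 | 1-[3-[(3-acetyl-2,4,6-trihydroxy-5-methylphenyl)methyl]-2,4,6-trihydroxy-5-(3-methylbut-2-en-1-yl)phenyl]butan-1-one (fully aromatic dimer) | CCCC(=O)c1c(O)c(CC=C(C)C)c(O)c(Cc2c(O)c(C)c(O)c(C(C)=O)c2O)c1O | intermediate
9 | geranyl acetate [(2E)-3,7-dimethylocta-2,6-dien-1-yl acetate] | CC(=O)OC/C=C(\C)CCC=C(C)C | starting material
10 | (4R)-2-acetyl-6-{[3-butanoyl-2,4,6-trihydroxy-5-(3-methylbut-2-en-1-yl)phenyl]methyl}-4-[(2E)-3,7-dimethylocta-2,6-dien-1-yl]-3,5-dihydroxy-4-methylcyclohexa-2,5-dien-1-one | CCCC(=O)c1c(O)c(CC=C(C)C)c(O)c(CC2=C(O)[C@@](C)(C/C=C(\C)CCC=C(C)C)C(O)=C(C(C)=O)C2=O)c1O | target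

**Step count and risks**

Total step count: 5. Longest linear sequence: 4 steps (1 → 2 → 3 → 8 → 10, steps 1, 2, 4 and 5).

Steps most likely to fail:

Step 5 (highest risk). The catalyst must choose ring B over ring A, carbon over oxygen, one face of ring B over the other, and must keep the E alkene; over-geranylation of ring A is limited only by stoichiometry. Fallback, setting out from 5 and coming back at 10: the allylation is moved to the monomer, where ring A cannot compete.
- 5 is treated with 9 under the same zerovalent-palladium/Trost-ligand catalysis, the ligand enantiomer again being chosen by trial, to give the dearomatised monomer (4R)-2-acetyl-4-[(2E)-3,7-dimethylocta-2,6-dien-1-yl]-3,5-dihydroxy-4-methylcyclohexa-2,5-dien-1-one F1.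
- F1 is a strong vinylogous acid, so it is separated from the aromatic ring-geranylated isomer by extraction into aqueous NaHCO3; if the ee is low it is upgraded by crystallising its cinchonidine or cinchonine salt (whichever gives crystals enriched in the R acid).
- In parallel, 3 is converted with aqueous formaldehyde and dimethylamine into its Mannich base 1-[3-[(dimethylamino)methyl]-2,4,6-trihydroxy-5-(3-methylbut-2-en-1-yl)phenyl]butan-1-one F2.
- Warming F1 with F2 in dioxane expels dimethylamine from F2 to give the ring A ortho-quinone methide 2-butanoyl-3,5-dihydroxy-6-methylidene-4-(3-methylbut-2-en-1-yl)cyclohexa-2,4-dien-1-one F3, which is captured by the free C6 of F1 to give 10.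

Step 4. The Mannich base can react with unconverted 5 to give the ring B homodimer, and methylene-bis(phloroglucinols) can exchange halves under warm basic conditions. Fallback, setting out from 5 and coming back at 8: equilibrium transfer of the bridge from a stable symmetric dimer.
- 5 is condensed with 0.5 equivalent of aqueous formaldehyde (dilute NaOH, rt) to the crystalline symmetric dimer bis(3-acetyl-2,4,6-trihydroxy-5-methylphenyl)methane F4.
- F4 is stirred with an excess of 3 in dilute aqueous Na2CO3 at rt (rottlerone-type exchange). It fragments by retro-Michael reaction into 7 and the phenolate of 5, and 7 is recaptured by 3 to give 8.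
- 8 is separated by chromatography, and the liberated 5 and unchanged F4 are recycled.

Step 2. Mono-C-prenylation in aqueous alkali is typically modest, with O-prenyl, 3,5-diprenyl and gem-diprenyl by-products. Fallback, setting out from 2 and coming back at 3: O-alkylation followed by an oxygen-to-carbon shift.
- 2 is O-alkylated at the non-chelated 4-hydroxyl (prenyl bromide, K2CO3, acetone, rt) to the aryl prenyl ether 1-[2,6-dihydroxy-4-[(3-methylbut-2-en-1-yl)oxy]phenyl]butan-1-one F5.
- Montmorillonite K10 in CH2Cl2 at 0 °C then promotes the formal [1,3] shift of the prenyl group to a ring carbon ortho to the ether oxygen; both ortho carbons are equivalent, so 3 is the only C-prenyl isomer.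

**Further compounds**

F1 | step 5 | (4R)-2-acetyl-4-[(2E)-3,7-dimethylocta-2,6-dien-1-yl]-3,5-dihydroxy-4-methylcyclohexa-2,5-dien-1-one | O=C1C=C(O)[C@@](C)(C/C=C(\C)CCC=C(C)C)C(O)=C1C(C)=O
F2 | step 5 | 1-[3-[(dimethylamino)methyl]-2,4,6-trihydroxy-5-(3-methylbut-2-en-1-yl)phenyl]butan-1-one | CCCC(=O)c1c(O)c(CC=C(C)C)c(O)c(CN(C)C)c1O
F3 | step 5 | 2-butanoyl-3,5-dihydroxy-6-methylidene-4-(3-methylbut-2-en-1-yl)cyclohexa-2,4-dien-1-one | CCCC(=O)C1=C(O)C(CC=C(C)C)=C(O)C(=C)C1=O
F4 | step 4 | bis(3-acetyl-2,4,6-trihydroxy-5-methylphenyl)methane | CC(=O)c1c(O)c(C)c(O)c(Cc2c(O)c(C)c(O)c(C(C)=O)c2O)c1O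
F5 | step 2 | 1-[2,6-dihydroxy-4-[(3-methylbut-2-en-1-yl)oxy]phenyl]butan-1-one | CCCC(=O)c1c(O)cc(OCC=C(C)C)cc1O
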